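**Retrosynthetic overview**
1. The target is 5,7,4'-trihydroxy-6,2',5'-trimethoxyflavone; the last step is hydrogenolysis of three benzyl ethers on O5, O7 and O4'.
2. Ring C is the only ring that is made: the O1–C2 bond is closed by iodine/DMSO oxidative cyclisation of a 2'-hydroxychalcone, after the non-chelated C6 hydroxyl has been methylated.
3. Feature: in ring A the ring oxygen O1 on C8a and the methoxy oxygen on C6 are para, and C5 and C7 also carry oxygen, so ring A is a masked 2,6-bis(benzyloxy)-1,4-benzoquinone. Its two C–H carbons (the future C4a and C8) are equivalent by symmetry.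
4. Key disconnection C4–C4a: the acyl radical of the ring B cinnamaldehyde adds to that quinone and gives the chalcone hydroquinone, in which the C8a hydroxyl is chelated to the ketone and the C6 hydroxyl is free.
5. The quinone comes from 3,5-bis(benzyloxy)phenol by Teuber oxidation; the enal comes from 2,5-dimethoxyphenol by O-benzylation, Vilsmeier formylation and Wittig two-carbon homologation.

Key step: step 5

Remark: flavone numbering (O1, C2 to C4, C4a, C5 to C8, C8a, ring B primed) is used for the intermediates, and both phenol starting materials are taken as catalogue compounds.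

**Step 1**
Reactants: 1 3,5-bis(benzyloxy)phenol
Product: 2 2,6-bis(benzyloxy)-1,4-benzoquinone
Conditions: (KSO3)2NO (2.5 equiv), KH2PO4, H2O/acetone, rt
Reagents that add atoms: potassium nitrosodisulfonate (Fremy's salt), [K+].[K+].[O]N(S(=O)(=O)[O-])S(=O)(=O)[O-]
Why: Teuber oxidation, in which the nitrosodisulfonate radical forms the phenoxyl radical and a second equivalent delivers oxygen to the free para carbon between the two benzyloxy groups, as in the conversion of 3,5-dimethoxyphenol into 2,6-dimethoxy-1,4-benzoquinone, so the para-quinone should form under buffered conditions that leave the benzyl ethers alone.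

**Step 2**
Reactants: 3 2,5-dimethoxyphenol
Product: 4 2-(benzyloxy)-1,4-dimethoxybenzene
Conditions: BnBr, K2CO3, DMF, 50 °C
Reagents that add atoms: benzyl bromide, BrCc1ccccc1
Why: Williamson ether synthesis on an unhindered phenoxide with a reactive benzylic halide should be clean and protects the future C4' oxygen as the same group used on ring A.

**Step 3**
Reactants: 4 2-(benzyloxy)-1,4-dimethoxybenzene
Product: 6 4-(benzyloxy)-2,5-dimethoxybenzaldehyde, via aryl iminium chloride 5 (not isolated)
Conditions: POCl3, DMF, 0 → 70 °C; then H2O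
Reagents that add atoms: N,N-dimethylformamide, CN(C)C=O; water, O
Why: Vilsmeier–Haack formylation of a 1,2,4-trialkoxybenzene should occur at the unhindered carbon para to the benzyloxy group and ortho to a methoxy group, the same position at which 1,2,4-trimethoxybenzene is formylated, and water hydrolyses the iminium salt to the aldehyde.

**Step 4**
Reactants: 6 4-(benzyloxy)-2,5-dimethoxybenzaldehyde
Product: 7 (E)-3-[4-(benzyloxy)-2,5-dimethoxyphenyl]prop-2-enal
Conditions: Ph3P=CHCHO (1.2 equiv), PhMe, 90 °C
Reagents that add atoms: (triphenylphosphoranylidene)acetaldehyde, O=CC=P(c1ccccc1)(c1ccccc1)c1ccccc1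
Why: Wittig olefination with the stabilised formylmethylene ylide should give the E enal in one step, and the small excess of ylide limits a second homologation to the dienal.

**Step 5**
Reactants: 2 2,6-bis(benzyloxy)-1,4-benzoquinone; 7 (E)-3-[4-(benzyloxy)-2,5-dimethoxyphenyl]prop-2-enal
Product: 9 (E)-1-[2,4-bis(benzyloxy)-3,6-dihydroxyphenyl]-3-[4-(benzyloxy)-2,5-dimethoxyphenyl]prop-2-en-1-one, via dienone tautomer 8 (not isolated)
Conditions: hν (450 nm LEDs), 7 (3 equiv, 0.5 M), PhH (degassed, Ar), rt
Reagents that add atoms: none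
Why: Light at 450 nm is absorbed by the n,π* band of quinone 2, whose triplet abstracts the formyl hydrogen of 7; the σ-type enoyl radical adds to one of the two equivalent unsubstituted ring carbons of 2 (the future C4a) to give a radical stabilised by the adjacent benzyloxy and carbonyl groups, hydrogen is returned from the semiquinone, and dienone 8 enolises to the aromatic hydroquinone 9, so the C4–C4a bond is formed. The closest known reaction is the photo-Friedel–Crafts acylation of 1,4-quinones by aldehydes (Klinger–Kolvenbach photoacylation), which is established for benzoquinone and naphthoquinone with aliphatic, aromatic and α,β-unsaturated aldehydes and gives 2',5'-dihydroxyaryl ketones; the present partners are more alkoxy-rich than the usual cases, which is where the risk lies. No ring is closed and no stereocentre remains in 9 (the sp3 carbon of 8 is lost on enolisation); the E geometry of the enal is carried over, and any Z isomer formed by the light converges on the same flavone in step 7. Regioselectivity is not an issue, because the two C–H carbons of 2 are related by the mirror plane through both carbonyls, and a second acylation at the future C8 is not expected, since 9 is a hydroquinone and no longer a radical acceptor. The selectivity that is needed is formyl C–H abstraction over abstraction from the benzylic O–CH2 groups (including the intramolecular one by the carbonyl flanked by the two ethers), over electron transfer from the electron-rich ring B and over oxetane formation at the enal double bond; it is sought through the excess and high concentration of 7, light that 7 hardly absorbs, benzene as a non-polar solvent that disfavours radical ion pairs, and exclusion of oxygen. The new ketone hydrogen-bonds the C8a hydroxyl and leaves the C6 hydroxyl free, which prepares step 6.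

**Step 6**
Reactants: 9 (E)-1-[2,4-bis(benzyloxy)-3,6-dihydroxyphenyl]-3-[4-(benzyloxy)-2,5-dimethoxyphenyl]prop-2-en-1-one
Product: 10 (E)-1-[2,4-bis(benzyloxy)-6-hydroxy-3-methoxyphenyl]-3-[4-(benzyloxy)-2,5-dimethoxyphenyl]prop-2-en-1-one
Conditions: MeI (1.1 equiv), K2CO3 (1.1 equiv), acetone, Ar, rt
Reagents that add atoms: iodomethane, CI
Why: Williamson O-methylation with one equivalent of base should go to the C6 hydroxyl, because the C8a hydroxyl is held in a hydrogen bond to the ketone and its phenoxide is delocalised into the carbonyl (the bias that allows monomethylation of 2,5-dihydroxyacetophenones at the 5-hydroxyl); argon protects the hydroquinone from autoxidation, and any flavanone formed by oxa-Michael closure is carried to the same flavone in step 7.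

**Step 7**
Reactants: 10 (E)-1-[2,4-bis(benzyloxy)-6-hydroxy-3-methoxyphenyl]-3-[4-(benzyloxy)-2,5-dimethoxyphenyl]prop-2-en-1-one
Product: 11 5,7-bis(benzyloxy)-2-[4-(benzyloxy)-2,5-dimethoxyphenyl]-6-methoxy-4H-chromen-4-one
Conditions: I2 (10 mol%), DMSO, 120 °C
Reagents that add atoms: none
Why: Iodine-catalysed oxidative cyclisation of a 2'-hydroxychalcone, in which the chelated C8a hydroxyl closes ring C by 6-endo-trig oxa-Michael addition (O1–C2), α-iodination and loss of HI introduce the C2=C3 double bond and DMSO reoxidises HI to I2; partial loss of the C5 benzyl group under these conditions would be harmless, since step 8 removes it anyway.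

**Step 8**
Reactants: 11 5,7-bis(benzyloxy)-2-[4-(benzyloxy)-2,5-dimethoxyphenyl]-6-methoxy-4H-chromen-4-one
Product: 12 5,7-dihydroxy-2-(4-hydroxy-2,5-dimethoxyphenyl)-6-methoxy-4H-chromen-4-one (CNP0509606.0)
Conditions: H2 (1 atm), Pd/C (10%), THF/MeOH, rt
Reagents that add atoms: none
Why: Catalytic hydrogenolysis should cleave the three benzyl aryl ethers and leave the three methyl ethers and the vinylogous-ester C2=C3 bond of the flavone intact, provided the reaction is stopped when hydrogen uptake ends.

**Compound list**
1 | 3,5-bis(benzyloxy)phenol | Oc1cc(OCc2ccccc2)cc(OCc2ccccc2)c1 | starting material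
2 | 2,6-bis(benzyloxy)-1,4-benzoquinone | O=C1C=C(OCc2ccccc2)C(=O)C(OCc2ccccc2)=C1 | intermediate
3 | 2,5-dimethoxyphenol | COc1ccc(OC)c(O)c1 | starting material
4 | 2-(benzyloxy)-1,4-dimethoxybenzene | COc1ccc(OC)c(OCc2ccccc2)c1 | intermediate
5 | N-[4-(benzyloxy)-2,5-dimethoxybenzylidene]-N-methylmethanaminium chloride (not isolated) | C[N+](C)=Cc1cc(OC)c(OCc2ccccc2)cc1OC.[Cl-] | intermediate
6 | 4-(benzyloxy)-2,5-dimethoxybenzaldehyde | O=Cc1cc(OC)c(OCc2ccccc2)cc1OC | intermediate
7 | (E)-3-[4-(benzyloxy)-2,5-dimethoxyphenyl]prop-2-enal | O=C/C=C/c1cc(OC)c(OCc2ccccc2)cc1OC | intermediate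
8 | rac-3,5-bis(benzyloxy)-6-{(E)-3-[4-(benzyloxy)-2,5-dimethoxyphenyl]prop-2-enoyl}-4-hydroxycyclohexa-2,4-dien-1-one (not isolated) | O=C(/C=C/c1cc(OC)c(OCc2ccccc2)cc1OC)C1C(=O)C=C(OCc2ccccc2)C(O)=C1OCc1ccccc1 | intermediate
9 | (E)-1-[2,4-bis(benzyloxy)-3,6-dihydroxyphenyl]-3-[4-(benzyloxy)-2,5-dimethoxyphenyl]prop-2-en-1-one | O=C(/C=C/c1cc(OC)c(OCc2ccccc2)cc1OC)c1c(O)cc(OCc2ccccc2)c(O)c1OCc1ccccc1 | intermediate
10 | (E)-1-[2,4-bis(benzyloxy)-6-hydroxy-3-methoxyphenyl]-3-[4-(benzyloxy)-2,5-dimethoxyphenyl]prop-2-en-1-one | O=C(/C=C/c1cc(OC)c(OCc2ccccc2)cc1OC)c1c(O)cc(OCc2ccccc2)c(OC)c1OCc1ccccc1 | intermediate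
11 | 5,7-bis(benzyloxy)-2-[4-(benzyloxy)-2,5-dimethoxyphenyl]-6-methoxy-4H-chromen-4-one | COc1cc(-c2cc(=O)c3c(OCc4ccccc4)c(OC)c(OCc4ccccc4)cc3o2)c(OC)cc1OCc1ccccc1 | intermediate
12 | 5,7-dihydroxy-2-(4-hydroxy-2,5-dimethoxyphenyl)-6-methoxy-4H-chromen-4-one | COc1cc(-c2cc(=O)c3c(O)c(OC)c(O)cc3o2)c(OC)cc1O | target

**Step count**
Total steps: 8. Longest linear sequence: 7 steps (steps 2 to 8, from 2,5-dimethoxyphenol 3).

**Steps most likely to fail**

Step 5 (key step). The excited quinone may abstract hydrogen from the benzylic O–CH2 groups, within 2 itself or from 7, instead of the formyl hydrogen. It may also be quenched by electron transfer from ring B, and the light may be absorbed by 7 and by the growing amount of 9, so that the acylation stalls at low conversion. The fallback uses no radical step and sets out from phenol 1 and aldehyde 6. Friedel–Crafts acetylation of 1 (Ac2O, BF3·OEt2, through the aryl acetate and Fries shift to the position ortho to the hydroxyl) should give 1-[2,4-bis(benzyloxy)-6-hydroxyphenyl]ethan-1-one F1. Elbs persulfate oxidation (K2S2O8, aq. KOH, pyridine, rt) introduces oxygen para to the phenol, between the two benzyloxy groups, as potassium 3-acetyl-2,6-bis(benzyloxy)-4-hydroxyphenyl sulfate F2. Dilute HCl hydrolyses this to 1-[2,4-bis(benzyloxy)-3,6-dihydroxyphenyl]ethan-1-one F3. Methylation of the non-chelated hydroxyl (MeI, K2CO3, acetone, Ar) gives 1-[2,4-bis(benzyloxy)-6-hydroxy-3-methoxyphenyl]ethan-1-one F4. Claisen–Schmidt condensation of F4 with 6 (KOH, EtOH, rt) comes back to the route at chalcone 10.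

Step 6. Both hydroxyls may be methylated, the hydroquinone may be oxidised to the acylquinone under basic conditions, or base-induced ring closure may give mixtures. The fallback sets out from 9 and closes ring C before the methylation, so that only one phenol is left. Oxa-Michael cyclisation (NaOAc, EtOH, reflux, Ar) should give rac-5,7-bis(benzyloxy)-2-[4-(benzyloxy)-2,5-dimethoxyphenyl]-6-hydroxy-2,3-dihydro-4H-chromen-4-one F5. Base-free methylation of its single hydroxyl (Me3SiCHN2, MeOH/PhMe, rt) gives rac-5,7-bis(benzyloxy)-2-[4-(benzyloxy)-2,5-dimethoxyphenyl]-6-methoxy-2,3-dihydro-4H-chromen-4-one F6. Dehydrogenation of the flavanone (I2 cat., DMSO, 120 °C) comes back to the route at flavone 11.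

Step 4. The electron-rich aldehyde may react slowly, and the product enal may react again with the ylide, so that mixtures with the dienal form. The fallback sets out from 6. Horner–Wadsworth–Emmons olefination (triethyl phosphonoacetate, NaH, THF) should give ethyl (E)-3-[4-(benzyloxy)-2,5-dimethoxyphenyl]prop-2-enoate F7. Reduction with i-Bu2AlH (CH2Cl2, −78 °C) gives (E)-3-[4-(benzyloxy)-2,5-dimethoxyphenyl]prop-2-en-1-ol F8. Allylic oxidation with MnO2 (CH2Cl2, rt) comes back to the route at enal 7.

**Further compounds**
F1 | step 5 | 1-[2,4-bis(benzyloxy)-6-hydroxyphenyl]ethan-1-one | CC(=O)c1c(O)cc(OCc2ccccc2)cc1OCc1ccccc1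
F2 | step 5 | potassium 3-acetyl-2,6-bis(benzyloxy)-4-hydroxyphenyl sulfate | CC(=O)c1c(O)cc(OCc2ccccc2)c(OS(=O)(=O)[O-])c1OCc1ccccc1.[K+]
F3 | step 5 | 1-[2,4-bis(benzyloxy)-3,6-dihydroxyphenyl]ethan-1-one | CC(=O)c1c(O)cc(OCc2ccccc2)c(O)c1OCc1ccccc1
F4 | step 5 | 1-[2,4-bis(benzyloxy)-6-hydroxy-3-methoxyphenyl]ethan-1-one | CC(=O)c1c(O)cc(OCc2ccccc2)c(OC)c1OCc1ccccc1
F5 | step 6 | rac-5,7-bis(benzyloxy)-2-[4-(benzyloxy)-2,5-dimethoxyphenyl]-6-hydroxy-2,3-dihydro-4H-chromen-4-one | COc1cc(C2CC(=O)c3c(OCc4ccccc4)c(O)c(OCc4ccccc4)cc3O2)c(OC)cc1OCc1ccccc1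
F6 | step 6 | rac-5,7-bis(benzyloxy)-2-[4-(benzyloxy)-2,5-dimethoxyphenyl]-6-methoxy-2,3-dihydro-4H-chromen-4-one | COc1cc(C2CC(=O)c3c(OCc4ccccc4)c(OC)c(OCc4ccccc4)cc3O2)c(OC)cc1OCc1ccccc1
F7 | step 4 | ethyl (E)-3-[4-(benzyloxy)-2,5-dimethoxyphenyl]prop-2-enoate | CCOC(=O)/C=C/c1cc(OC)c(OCc2ccccc2)cc1OC
F8 | step 4 | (E)-3-[4-(benzyloxy)-2,5-dimethoxyphenyl]prop-2-en-1-ol | OC/C=C/c1cc(OC)c(OCc2ccccc2)cc1OC
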